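The quaternary oxirane carbon C2 carries the benzene ring, the ring oxygen and two CH2–O arms (oxirane C3 and the exocyclic CH2 of the cinnamate), so the target is a disguised 2-arylglycerol with enantiotopic hydroxymethyl groups. The route rests on telling these arms apart: a lipase moves the cinnamoyl group of vinyl cinnamate onto one primary hydroxyl of the achiral aryl triol, which installs the side-chain ester and creates the only stereocentre in one operation. Its precursor is the symmetric 2-arylpropane-1,2,3-triol that already bears the aryl isobutyrate and the free aldehyde, built from a metalated bromophenol acetal and protected dihydroxyacetone. Mesylation of the other arm and closure by the tertiary hydroxyl finish the oxirane.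

Key step: step 5

Assumption: the arm preferred by a lipase cannot be derived from first principles for this substrate, so the route assumes that a screen of commercial lipases (immobilized Candida antarctica lipase B, Burkholderia cepacia lipase and relatives) delivers one that acylates the pro-R hydroxymethyl group.

Step 1
Reactants: 1 4-bromo-3-hydroxybenzaldehyde
Product: 2 2-bromo-5-(1,3-dioxolan-2-yl)phenol
Conditions: ethylene glycol (3 equiv), p-TsOH·H2O (cat.), toluene, reflux, azeotropic removal of water
Reagents that add atoms: ethylene glycol, OCCO
Why: Acid-catalysed acetalisation with azeotropic removal of water should convert the aldehyde into its 1,3-dioxolane, which shields it from the organometallic reagents of step 2, while the phenol and the aryl bromide are untouched.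

Step 2
Reactants: 2 2-bromo-5-(1,3-dioxolan-2-yl)phenol, 3 2,2-dimethyl-1,3-dioxan-5-one
Product: 6 5-[4-(1,3-dioxolan-2-yl)-2-hydroxyphenyl]-2,2-dimethyl-1,3-dioxan-5-ol, via dilithiated phenoxide 4 (not isolated), via arylcerium dichloride 5 (not isolated)
Conditions: n-BuLi (2.1 equiv), THF, -78 to -40 °C; anhydrous CeCl3 (1.3 equiv), -78 °C; then 3, -78 to 0 °C; aq. NH4Cl
Reagents that add atoms: none
Why: One equivalent of n-BuLi deprotonates the phenol and the second effects bromine–lithium exchange ortho to the phenoxide, transmetalation to the less basic, more oxophilic organocerium curbs enolisation of ketone 3, and 1,2-addition of the aryl–metal bond to the carbonyl (organocerium addition to a ketone) should give the achiral tertiary carbinol after protonation.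

Step 3
Reactants: 6 5-[4-(1,3-dioxolan-2-yl)-2-hydroxyphenyl]-2,2-dimethyl-1,3-dioxan-5-ol
Product: 7 5-(1,3-dioxolan-2-yl)-2-(5-hydroxy-2,2-dimethyl-1,3-dioxan-5-yl)phenyl 2-methylpropanoate
Conditions: isobutyryl chloride (1.05 equiv), Et3N (1.5 equiv), CH2Cl2, 0 °C
Reagents that add atoms: isobutyryl chloride, CC(C)C(=O)Cl
Why: The triethylammonium phenoxide is acylated rapidly by the acid chloride (O-acylation of a phenol), whereas the tertiary alcohol flanked by the aryl ring and two ring CH2 groups should not react without an acyl-transfer catalyst, and both acetals are stable to the amine-buffered medium.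

Step 4
Reactants: 7 5-(1,3-dioxolan-2-yl)-2-(5-hydroxy-2,2-dimethyl-1,3-dioxan-5-yl)phenyl 2-methylpropanoate
Product: 8 5-formyl-2-(1,2,3-trihydroxypropan-2-yl)phenyl 2-methylpropanoate (achiral)
Conditions: 1 M aq. HCl, THF, 23 °C; neutral work-up, used promptly
Reagents that add atoms: water, O
Why: Dilute aqueous acid hydrolyses the six-membered acetonide and the aryl dioxolane in one operation (acetal hydrolysis), while the hindered aryl isobutyrate, which needs much harsher acid or base to cleave, should remain, and the product with two identical hydroxymethyl arms is still achiral.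

Step 5
Reactants: 8 5-formyl-2-(1,2,3-trihydroxypropan-2-yl)phenyl 2-methylpropanoate, 9 vinyl (E)-cinnamate
Product: 10 (2R)-2-[4-formyl-2-(2-methylpropanoyloxy)phenyl]-2,3-dihydroxypropyl (2E)-3-phenylprop-2-enoate
Conditions: immobilized Candida antarctica lipase B, 9 (3 equiv), dry MTBE, 4 Å MS, 35 °C; stopped at full consumption of 8, enzyme filtered off
Reagents that add atoms: none
Why: The catalytic serine of the lipase is acylated by 9 with loss of vinyl alcohol, which tautomerises to acetaldehyde and makes the transfer irreversible; the cinnamoyl-enzyme is then attacked by whichever primary hydroxyl of 8 the chiral pocket presents to it, so an ester C–O bond is formed and no ring is closed. The closest known reaction type is the lipase-mediated enantiotopic-group-selective acylation of prochiral 2-substituted propane-1,3-diols and 2-substituted glycerols with vinyl esters. The new quaternary stereocentre is controlled solely by the enzyme, which tells the bulky ortho-acyloxyaryl group from the small tertiary hydroxyl on the prochiral carbon and should acylate the pro-R hydroxymethyl arm to give the (R)-monoester. The step needs enantiotopic-group selectivity and chemoselectivity: the tertiary hydroxyl is too hindered to reach the acyl-enzyme, the phenol is blocked as a branched, ortho-shielded ester that is a poor acyl donor, and the aldehyde is a bystander. Any further acylation to the achiral bis-cinnamate removes the minor enantiomer of the monoester faster and so should only sharpen the enantiomeric purity. The medium is neutral, so the 1,3-shift of the cinnamoyl group that would racemise 10 is not triggered.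

Step 6
Reactants: 10 (2R)-2-[4-formyl-2-(2-methylpropanoyloxy)phenyl]-2,3-dihydroxypropyl (2E)-3-phenylprop-2-enoate
Product: 11 (2S)-2-[4-formyl-2-(2-methylpropanoyloxy)phenyl]-2-hydroxy-3-(methanesulfonyloxy)propyl (2E)-3-phenylprop-2-enoate
Conditions: MsCl (1.1 equiv), 2,4,6-collidine (2 equiv), CH2Cl2, -10 °C; cold dilute citric acid wash, crude used at once
Reagents that add atoms: methanesulfonyl chloride, CS(=O)(=O)Cl
Why: Sulfonylation with MsCl and the weak, hindered base collidine should occur only at the unhindered primary hydroxyl (selective O-mesylation), the tertiary benzylic hydroxyl being too encumbered and the cold, weakly basic medium keeping the cinnamoyl group from migrating; the stereocentre is untouched and its descriptor becomes S only because the mesyloxymethyl arm now outranks the cinnamoyloxymethyl arm.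

Step 7
Reactants: 11 (2S)-2-[4-formyl-2-(2-methylpropanoyloxy)phenyl]-2-hydroxy-3-(methanesulfonyloxy)propyl (2E)-3-phenylprop-2-enoate
Product: 12 [(2R)-2-[4-formyl-2-(2-methylpropanoyloxy)phenyl]oxiran-2-yl]methyl (2E)-3-phenylprop-2-enoate (target CNP0236352.2)
Conditions: DBU (1.2 equiv), MeCN, 0 °C
Reagents that add atoms: none
Why: DBU generates the tertiary alkoxide in low concentration, which displaces the adjacent primary mesylate in a 3-exo-tet intramolecular Williamson etherification helped by the gem-disubstituent effect of the fully substituted carbon; no bond to the stereocentre is made or broken, so the R configuration follows directly from 10, and the aprotic medium should spare the aryl ester, the cinnamate and the aldehyde.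

Compound list
1 | 4-bromo-3-hydroxybenzaldehyde | O=Cc1ccc(Br)c(O)c1 | starting material
2 | 2-bromo-5-(1,3-dioxolan-2-yl)phenol | Oc1cc(C2OCCO2)ccc1Br | intermediate
3 | 2,2-dimethyl-1,3-dioxan-5-one | CC1(C)OCC(=O)CO1 | starting material
4 | lithium 5-(1,3-dioxolan-2-yl)-2-lithiophenoxide (dilithiated phenoxide) | [Li]Oc1cc(C2OCCO2)ccc1[Li] | intermediate
5 | dichloro[4-(1,3-dioxolan-2-yl)-2-(lithiooxy)phenyl]cerium (arylcerium dichloride) | [Li]Oc1cc(C2OCCO2)ccc1[Ce](Cl)Cl | intermediate
6 | 5-[4-(1,3-dioxolan-2-yl)-2-hydroxyphenyl]-2,2-dimethyl-1,3-dioxan-5-ol | Oc1cc(C2OCCO2)ccc1C1(O)COC(C)(C)OC1 | intermediate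
7 | 5-(1,3-dioxolan-2-yl)-2-(5-hydroxy-2,2-dimethyl-1,3-dioxan-5-yl)phenyl 2-methylpropanoate | CC(C)C(=O)Oc1cc(C2OCCO2)ccc1C1(O)COC(C)(C)OC1 | intermediate
8 | 5-formyl-2-(1,2,3-trihydroxypropan-2-yl)phenyl 2-methylpropanoate (achiral) | CC(C)C(=O)Oc1cc(C=O)ccc1C(O)(CO)CO | intermediate
9 | vinyl (E)-cinnamate, ethenyl (2E)-3-phenylprop-2-enoate | C=COC(=O)/C=C/c1ccccc1 | starting material
10 | (2R)-2-[4-formyl-2-(2-methylpropanoyloxy)phenyl]-2,3-dihydroxypropyl (2E)-3-phenylprop-2-enoate | CC(C)C(=O)Oc1cc(C=O)ccc1[C@](O)(COC(=O)/C=C/c1ccccc1)CO | intermediate
11 | (2S)-2-[4-formyl-2-(2-methylpropanoyloxy)phenyl]-2-hydroxy-3-(methanesulfonyloxy)propyl (2E)-3-phenylprop-2-enoate | CC(C)C(=O)Oc1cc(C=O)ccc1[C@](O)(COC(=O)/C=C/c1ccccc1)COS(C)(=O)=O | intermediate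
12 | [(2R)-2-[4-formyl-2-(2-methylpropanoyloxy)phenyl]oxiran-2-yl]methyl (2E)-3-phenylprop-2-enoate | CC(C)C(=O)Oc1cc(C=O)ccc1[C@]1(COC(=O)/C=C/c2ccccc2)CO1 | target

Total step count: 7. Longest linear sequence: 7 steps (1 to 12); compounds 3 and 9 are bought and enter in steps 2 and 5.

Steps most likely to fail

Step 5. The enzyme may discriminate the two hydroxymethyl arms poorly, transfer the conjugated acyl group too slowly, or use the aryl ester as an acyl donor. The fallback sets out from triol 8 and differentiates the arms without an enzyme. A copper–bis(oxazoline)-catalysed enantiotopic-group-selective sulfonylation would be used: Cu(OTf)2 (divalent copper), the enantiomer of 2,2'-(propane-2,2-diyl)bis(4-phenyl-4,5-dihydrooxazole) that gives the required sense, TsCl, Na2CO3, MeCN, 0 °C. The copper chelate of the tertiary and one primary hydroxyl directs tosylation to that arm and should give (2S)-2-[4-formyl-2-(2-methylpropanoyloxy)phenyl]-2,3-dihydroxypropyl 4-methylbenzenesulfonate F1. Cinnamoyl chloride and 2,4,6-collidine in CH2Cl2 at 0 °C would then esterify the remaining primary hydroxyl to (2S)-2-[4-formyl-2-(2-methylpropanoyloxy)phenyl]-2-hydroxy-3-(tosyloxy)propyl (E)-cinnamate F2. DBU in MeCN would close the oxirane by displacement of the tosylate, and the fallback comes back to the route at compound 12. The cinnamate is put on before closure so that no free 2-arylglycidol is ever present.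

Step 2. The doubly charged aryl metal may form incompletely or aggregate, and the ketone may be enolised instead of attacked. The fallback sets out from phenol 2, which would be benzylated (BnBr, K2CO3, DMF) to 2-[3-(benzyloxy)-4-bromophenyl]-1,3-dioxolane F3. Bromine–lithium exchange with n-BuLi (1.05 equiv) in THF at -78 °C should give the monoanionic [2-(benzyloxy)-4-(1,3-dioxolan-2-yl)phenyl]lithium F4. This would be added directly to ketone 3 at -78 °C to give 5-[2-(benzyloxy)-4-(1,3-dioxolan-2-yl)phenyl]-2,2-dimethyl-1,3-dioxan-5-ol F5. Hydrogenolysis (H2, Pd/C, EtOAc with a trace of Et3N) would free the phenol, and the fallback comes back to the route at compound 6.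

Step 7. The tertiary alkoxide may attack the neighbouring aryl ester, shifting the isobutyryl group off the phenol oxygen, or the cinnamoyl group may migrate before the mesylate is displaced. The fallback sets out from diol 10 and avoids both the sulfonate and a free alkoxide. A Mitsunobu cyclodehydration (PPh3, DIAD, toluene, 0 to 23 °C) would turn the primary hydroxyl into an oxyphosphonium leaving group, which the tertiary hydroxyl displaces with retention at the stereocentre. The fallback comes back to the route at compound 12 and makes no new compound.

Further compounds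
F1 | step 5 | (2S)-2-[4-formyl-2-(2-methylpropanoyloxy)phenyl]-2,3-dihydroxypropyl 4-methylbenzenesulfonate | CC(C)C(=O)Oc1cc(C=O)ccc1[C@](O)(CO)COS(=O)(=O)c1ccc(C)cc1
F2 | step 5 | (2S)-2-[4-formyl-2-(2-methylpropanoyloxy)phenyl]-2-hydroxy-3-(tosyloxy)propyl (2E)-3-phenylprop-2-enoate | CC(C)C(=O)Oc1cc(C=O)ccc1[C@](O)(COC(=O)/C=C/c1ccccc1)COS(=O)(=O)c1ccc(C)cc1
F3 | step 2 | 2-[3-(benzyloxy)-4-bromophenyl]-1,3-dioxolane | Brc1ccc(C2OCCO2)cc1OCc1ccccc1
F4 | step 2 | [2-(benzyloxy)-4-(1,3-dioxolan-2-yl)phenyl]lithium | [Li]c1ccc(C2OCCO2)cc1OCc1ccccc1
F5 | step 2 | 5-[2-(benzyloxy)-4-(1,3-dioxolan-2-yl)phenyl]-2,2-dimethyl-1,3-dioxan-5-ol | OC1(c2ccc(C3OCCO3)cc2OCc2ccccc2)COC(C)(C)OC1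
F0 | step 7 | none | none
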